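**Retrosynthetic overview**
1. Target 10 ← triacetate 9 by mild removal of three aryl acetates; 9 ← 6-allyl triacetate 8 by cross-metathesis with 2-methyl-2-butene (allyl → prenyl).
2. 8 ← 5-O-allyl coumarin 6 by aromatic Claisen rearrangement, which sets the C6–C bond at the only free ortho position of O5.
3. 6 ← salicylaldehyde 2 + 2,4-dihydroxyphenylacetic acid 3 by Perkin–Oglialoro condensation; this forms the pyranone ring, the only ring made in the route (benzene rings A and B are bought).
4. 2 ← symmetric 2,6-dihydroxy-4-methoxybenzaldehyde 1 by mono-O-allylation; the allyl ether both differentiates the two phenols (fixing which oxygen becomes the lactone oxygen) and later delivers the C6 carbon chain.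

Assumption: the target has no stereocentre and no E/Z element (the prenyl alkene carries two identical methyls), so it is one achiral compound and needs no stereocontrol; 1 and 3 are taken as catalogue chemicals.

**Route**

Step 1
Reactants: 1 2,6-dihydroxy-4-methoxybenzaldehyde
Product: 2 2-(allyloxy)-6-hydroxy-4-methoxybenzaldehyde
Conditions: allyl bromide (1.05 equiv), K2CO3 (1.1 equiv), acetone, 56 °C, 4 h
Reagents that add atoms: allyl bromide, C=CCBr
Why: Williamson ether synthesis on a symmetric diol; after the first alkylation the remaining OH is locked in a hydrogen bond to the aldehyde and is far less nucleophilic, so the mono-ether predominates.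

Step 2
Reactants: 2 2-(allyloxy)-6-hydroxy-4-methoxybenzaldehyde; 3 2,4-dihydroxyphenylacetic acid
Product: 6 5-(allyloxy)-3-(2,4-diacetoxyphenyl)-7-methoxycoumarin, via mixed anhydride 4 (not isolated), via aryl ester 5 (not isolated)
Conditions: Ac2O (solvent), KOAc (3 equiv), 120 °C, 12 h, N2
Reagents that add atoms: acetic anhydride, CC(=O)OC(C)=O
Why: Perkin–Oglialoro coumarin synthesis: the acid is acetylated and activated as its mixed anhydride, acylates the only free phenol of 2, and acetate-mediated intramolecular aldol condensation onto the ortho aldehyde closes the pyranone with unambiguous regiochemistry.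

Step 3
Reactants: 6 5-(allyloxy)-3-(2,4-diacetoxyphenyl)-7-methoxycoumarin
Product: 8 5-acetoxy-6-allyl-3-(2,4-diacetoxyphenyl)-7-methoxycoumarin, via 6-allyl-5-hydroxycoumarin 7 (not isolated)
Conditions: PhNEt2, 200 °C (sealed tube), 3 h; then Ac2O, pyridine, DMAP (cat.), 23 °C
Reagents that add atoms: acetic anhydride, CC(=O)OC(C)=O
Why: Aromatic Claisen rearrangement ([3,3]-sigmatropic) moves the allyl group to C6, the only unsubstituted ortho carbon (the other is ring-fusion C4a); capping the new phenol as the acetate gives one defined triacetate and prevents acetyl scrambling or cyclisation onto the alkene.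

Step 4
Reactants: 8 5-acetoxy-6-allyl-3-(2,4-diacetoxyphenyl)-7-methoxycoumarin
Product: 9 5-acetoxy-3-(2,4-diacetoxyphenyl)-7-methoxy-6-(3-methylbut-2-en-1-yl)coumarin
Conditions: 2-methyl-2-butene (excess), second-generation Grubbs catalyst RuCl2(=CHPh)(PCy3)(H2IMes) (5 mol %), CH2Cl2, 40 °C (sealed), 12 h
Reagents that add atoms: 2-methyl-2-butene, CC=C(C)C
Why: Olefin cross-metathesis swaps the terminal CH2 of the allyl group for an isopropylidene unit; the trisubstituted product and the conjugated C3=C4 bond of the coumarin do not react further, and the new alkene has no E/Z isomers.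

Step 5
Reactants: 9 5-acetoxy-3-(2,4-diacetoxyphenyl)-7-methoxy-6-(3-methylbut-2-en-1-yl)coumarin
Product: 10 3-(2,4-dihydroxyphenyl)-5-hydroxy-7-methoxy-6-(3-methylbut-2-en-1-yl)coumarin (target)
Conditions: N2H4·H2O (3.5 equiv), THF, 0 °C, argon, 1 h; then dilute aqueous AcOH work-up
Reagents that add atoms: none
Why: Chemoselective hydrazinolysis of the three activated aryl acetates under near-neutral, non-acidic conditions leaves the lactone, the methyl ether and the acid-sensitive ortho-prenyl phenol untouched, and avoids lactone opening that could re-close on the other oxygen.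

**Compound list**
1 | 2,6-dihydroxy-4-methoxybenzaldehyde | COc1cc(O)c(C=O)c(O)c1 | starting material
2 | 2-(allyloxy)-6-hydroxy-4-methoxybenzaldehyde | C=CCOc1cc(OC)cc(O)c1C=O | intermediate
3 | 2,4-dihydroxyphenylacetic acid | OC(=O)Cc1ccc(O)cc1O | starting material
4 | acetic 2-(2,4-diacetoxyphenyl)acetic anhydride (mixed anhydride) | CC(=O)OC(=O)Cc1ccc(OC(C)=O)cc1OC(C)=O | intermediate (not isolated)
5 | 3-(allyloxy)-2-formyl-5-methoxyphenyl 2-(2,4-diacetoxyphenyl)acetate (aryl ester) | C=CCOc1cc(OC)cc(OC(=O)Cc2ccc(OC(C)=O)cc2OC(C)=O)c1C=O | intermediate (not isolated)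
6 | 5-(allyloxy)-3-(2,4-diacetoxyphenyl)-7-methoxycoumarin | C=CCOc1cc(OC)cc2oc(=O)c(-c3ccc(OC(C)=O)cc3OC(C)=O)cc12 | intermediate
7 | 6-allyl-3-(2,4-diacetoxyphenyl)-5-hydroxy-7-methoxycoumarin | C=CCc1c(OC)cc2oc(=O)c(-c3ccc(OC(C)=O)cc3OC(C)=O)cc2c1O | intermediate (not isolated)
8 | 5-acetoxy-6-allyl-3-(2,4-diacetoxyphenyl)-7-methoxycoumarin | C=CCc1c(OC)cc2oc(=O)c(-c3ccc(OC(C)=O)cc3OC(C)=O)cc2c1OC(C)=O | intermediate
9 | 5-acetoxy-3-(2,4-diacetoxyphenyl)-7-methoxy-6-(3-methylbut-2-en-1-yl)coumarin | CC(C)=CCc1c(OC)cc2oc(=O)c(-c3ccc(OC(C)=O)cc3OC(C)=O)cc2c1OC(C)=O | intermediate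
10 | 3-(2,4-dihydroxyphenyl)-5-hydroxy-7-methoxy-6-(3-methylbut-2-en-1-yl)coumarin | COc1cc2oc(=O)c(-c3ccc(O)cc3O)cc2c(O)c1CC=C(C)C | target

**Totals**
Total step count: 5. Longest linear sequence: 5 steps (1 → 2 → 6 → 8 → 9 → 10; acid 3 enters at step 2).

**Steps most likely to fail**

Step 2 (Perkin–Oglialoro condensation). The aldehyde is flanked by two ortho oxygens, acid 3 can self-lactonise to a benzofuranone, and acetate itself can condense, so the yield may be poor.

Step 3 (Claisen rearrangement). At 200 °C the rearrangement may be accompanied by migration towards C8, decomposition or acetyl transfer. The fallback installs the prenyl group directly by an O-to-C shift and bypasses steps 3 and 4; it sets out from 1 and comes back to the route at 10. Aldehyde 1 is mono-O-alkylated with prenyl bromide (K2CO3, acetone) to 2-hydroxy-4-methoxy-6-[(3-methylbut-2-en-1-yl)oxy]benzaldehyde F1. Perkin–Oglialoro condensation of F1 with 3 under the step 2 conditions proceeds through mixed anhydride 4 and 2-formyl-5-methoxy-3-[(3-methylbut-2-en-1-yl)oxy]phenyl 2-(2,4-diacetoxyphenyl)acetate F2 (not isolated) to give 3-(2,4-diacetoxyphenyl)-7-methoxy-5-[(3-methylbut-2-en-1-yl)oxy]coumarin F3. Stirring F3 over magnesium silicate MgSiO3 (Florisil) in toluene at 60 °C promotes a [1,3] prenyl shift from O5 to the ortho carbon C6, giving 3-(2,4-diacetoxyphenyl)-5-hydroxy-7-methoxy-6-(3-methylbut-2-en-1-yl)coumarin F4. F4 is deacetylated under the step 5 conditions to 10.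

Step 5 (final deacetylation). Hydrazine could attack the lactone (hydrazide formation, or opening and re-closure on O5 to give the 8-prenyl isomer), and the free polyphenol may degrade; acidic alternatives would cyclise the ortho-prenyl phenol to a chroman. The fallback removes the acetates with acid at the allyl stage, where acid is tolerated, and makes the prenyl group last; it sets out from 8 and comes back to the route at 10. Triacetate 8 is methanolysed with HCl in MeOH at 50 °C to 6-allyl-3-(2,4-dihydroxyphenyl)-5-hydroxy-7-methoxycoumarin F5. Cross-metathesis of F5 with excess 2-methyl-2-butene (second-generation Grubbs catalyst RuCl2(=CHPh)(PCy3)(H2IMes), CH2Cl2/THF, 40 °C) gives 10.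

**Further compounds**
F1 | step 3 | 2-hydroxy-4-methoxy-6-[(3-methylbut-2-en-1-yl)oxy]benzaldehyde | CC(C)=CCOc1cc(OC)cc(O)c1C=O
F2 | step 3 | 2-formyl-5-methoxy-3-[(3-methylbut-2-en-1-yl)oxy]phenyl 2-(2,4-diacetoxyphenyl)acetate | CC(C)=CCOc1cc(OC)cc(OC(=O)Cc2ccc(OC(C)=O)cc2OC(C)=O)c1C=O
F3 | step 3 | 3-(2,4-diacetoxyphenyl)-7-methoxy-5-[(3-methylbut-2-en-1-yl)oxy]coumarin | CC(C)=CCOc1cc(OC)cc2oc(=O)c(-c3ccc(OC(C)=O)cc3OC(C)=O)cc12
F4 | step 3 | 3-(2,4-diacetoxyphenyl)-5-hydroxy-7-methoxy-6-(3-methylbut-2-en-1-yl)coumarin | CC(C)=CCc1c(OC)cc2oc(=O)c(-c3ccc(OC(C)=O)cc3OC(C)=O)cc2c1O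
F5 | step 5 | 6-allyl-3-(2,4-dihydroxyphenyl)-5-hydroxy-7-methoxycoumarin | C=CCc1c(OC)cc2oc(=O)c(-c3ccc(O)cc3O)cc2c1O
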